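**Retrosynthetic overview**
1. Endgame: the acid comes from its tert-butyl ester; before that come tigloylation of the 8β-alcohol, twofold α-methylenation (C11 and C4) and α-face reduction of a C8 ketone.
2. Feature used: in the cyclohexane C5–C6–C7–C8–C9–C10, C9 is the only CH2. It sits between the O-bearing C8 and the quaternary C10, which carries the vinyl group C1=C2 and the methyl C14. C10 can therefore be carried as a non-stereogenic C(CH3)(CH=CH2)2 carbon, and one vinyl CH becomes C9.
3. Key disconnection C8=C9: enol-ether ring-closing metathesis of a lactone triene that must pick one of the two diastereotopic C10 vinyl groups. This closes the carbocycle (second ring) and sets C10.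
4. The triene comes from a trans-γ-lactone methyl ketone (first ring), made by a Mukaiyama aldol (C6–C7) of a C6 aldehyde with the levulinate enol silane; C6 by Felkin control, C7 by equilibration.
5. The aldehyde comes from an auxiliary-controlled alkylation (C4–C5, sets C5) of the imide of the methyl-divinyl acid, itself from a Johnson–Claisen rearrangement (C5–C10) of the dienol with orthoacetate.

Key step: step 10

Assumption: elemane numbering is used throughout (ring C5–C10; lactone C6–O–C12; C13 on C11, C3 on C4, C15 the acid carbon), β is the face of the C14 methyl, and the (E)-dienol is taken as purchasable, its geometry being lost in the Claisen step.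

**Route**

Step 1
Reactants: 1 (E)-3-methylpenta-2,4-dien-1-ol; 2 triethyl orthoacetate
Product: 4 ethyl 3-ethenyl-3-methylpent-4-enoate, via mixed ketene acetal 3 (not isolated)
Conditions: EtCO2H (cat.), 2 as solvent, 140 °C, EtOH distilled off
Reagents that add atoms: none
Why: Johnson–Claisen rearrangement: acid-catalysed exchange and loss of ethanol should give ketene acetal 3, whose chair [3,3] shift joins the acetate carbon (C5) to the methyl-bearing diene carbon and so creates the quaternary, non-stereogenic C10 with its two vinyl groups.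

Step 2
Reactants: 4 ethyl 3-ethenyl-3-methylpent-4-enoate
Product: 5 3-ethenyl-3-methylpent-4-enoic acid
Conditions: LiOH·H2O, THF/MeOH/H2O, 50 °C; then 1 M HCl
Reagents that add atoms: lithium hydroxide, [Li+].[OH-]
Why: Ester saponification; the α-CH2 is unbranched, so hydroxide addition to the carbonyl should not be blocked by the neighbouring quaternary carbon.

Step 3
Reactants: 5 3-ethenyl-3-methylpent-4-enoic acid; 6 (S)-4-benzyl-1,3-oxazolidin-2-one
Product: 8 (S)-4-benzyl-3-(3-ethenyl-3-methylpent-4-enoyl)-1,3-oxazolidin-2-one, via mixed pivalic anhydride 7 (not isolated)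
Conditions: PivCl, Et3N, THF, −20 °C; then 6, LiCl, −20 °C → rt
Reagents that add atoms: none
Why: N-Acylation of the oxazolidinone through a mixed anhydride; the nucleophile should attack the CH2-flanked carbonyl of 7 in preference to the pivaloyl carbonyl.

Step 4
Reactants: 8 (S)-4-benzyl-3-(3-ethenyl-3-methylpent-4-enoyl)-1,3-oxazolidin-2-one; 9 tert-butyl bromoacetate
Product: 11 tert-butyl (3S)-3-{[(4S)-4-benzyl-2-oxo-1,3-oxazolidin-3-yl]carbonyl}-4-ethenyl-4-methylhex-5-enoate, via sodium enolate 10 (not isolated)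
Conditions: NaHMDS, THF, −78 °C; then 9, −78 → −30 °C
Reagents that add atoms: none
Why: Evans asymmetric alkylation: the chelated (Z)-enolate 10 should be alkylated on the face away from the benzyl group by the small, reactive α-bromo ester, which sets C5 (S) and attaches C4/C15.

Step 5
Reactants: 11 tert-butyl (3S)-3-{[(4S)-4-benzyl-2-oxo-1,3-oxazolidin-3-yl]carbonyl}-4-ethenyl-4-methylhex-5-enoate
Product: 12 tert-butyl (3S)-4-ethenyl-3-(hydroxymethyl)-4-methylhex-5-enoate
Conditions: LiBH4, MeOH (1 equiv), Et2O, 0 °C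
Reagents that add atoms: none
Why: Reductive removal of the auxiliary (imide to primary alcohol with LiBH4), which should leave the tert-butyl ester and C5 untouched at 0 °C and return the oxazolidinone.

Step 6
Reactants: 12 tert-butyl (3S)-4-ethenyl-3-(hydroxymethyl)-4-methylhex-5-enoate
Product: 13 tert-butyl (3S)-4-ethenyl-3-formyl-4-methylhex-5-enoate
Conditions: Dess–Martin periodinane, CH2Cl2, 0 °C → rt; used at once
Reagents that add atoms: none
Why: Dess–Martin oxidation under non-basic conditions, so the α-stereocentre C5 of the new C6 aldehyde should not epimerise.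

Step 7
Reactants: 14 methyl levulinate
Product: 15 methyl (Z)-4-(trimethylsilyloxy)pent-3-enoate
Conditions: TMSCl, NaI, Et3N, MeCN, rt; distilled
Reagents that add atoms: chlorotrimethylsilane, C[Si](C)(C)Cl
Why: Silyl enol ether formation under equilibrating conditions (TMSI formed in situ, Et3N), which should favour the more substituted C3=C4 enol ether whose nucleophilic carbon is the future C7.

Step 8
Reactants: 13 tert-butyl (3S)-4-ethenyl-3-formyl-4-methylhex-5-enoate; 15 methyl (Z)-4-(trimethylsilyloxy)pent-3-enoate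
Product: 18 tert-butyl (3S)-3-[(2R,3S)-3-acetyl-5-oxooxolan-2-yl]-4-ethenyl-4-methylhex-5-enoate (trans-lactone methyl ketone), via Felkin aldol adduct 16 (not isolated), via C7-epimeric lactone mixture 17 (not isolated)
Conditions: BF3·OEt2, CH2Cl2, −78 °C; aq. NaHCO3; then CSA (cat.), CH2Cl2, rt; then DBU (cat.), rt
Reagents that add atoms: none
Why: Mukaiyama aldol through an open transition state, in which the enol silane should add to the BF3-bound aldehyde anti to the quaternary C10 substituent (Felkin–Anh, sets C6), followed by lactonisation of the γ-hydroxy methyl ester (the tert-butyl ester does not compete) and base equilibration α to the ketone, which should settle C7 in the more stable trans-lactone.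

Step 9
Reactants: 18 tert-butyl (3S)-3-[(2R,3S)-3-acetyl-5-oxooxolan-2-yl]-4-ethenyl-4-methylhex-5-enoate
Product: 20 tert-butyl (3S)-3-[(2R,3S)-3-{1-[tert-butyl(dimethyl)silyloxy]ethenyl}-5-oxooxolan-2-yl]-4-ethenyl-4-methylhex-5-enoate, via lithium enolate 19 (not isolated)
Conditions: LDA (1.05 equiv), THF, −78 °C; then TBSOTf, −78 °C
Reagents that add atoms: tert-butyldimethylsilyl trifluoromethanesulfonate, CC(C)(C)[Si](C)(C)OS(=O)(=O)C(F)(F)F
Why: Kinetic enolisation of the methyl ketone at its CH3 group and O-silylation; the tertiary C7–H is removed more slowly, so C7 should neither epimerise nor expel the lactone oxygen.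

Step 10
Reactants: 20 tert-butyl (3S)-3-[(2R,3S)-3-{1-[tert-butyl(dimethyl)silyloxy]ethenyl}-5-oxooxolan-2-yl]-4-ethenyl-4-methylhex-5-enoate
Product: 21 tert-butyl 8-(tert-butyldimethylsilyloxy)-3,13-dinorelema-1,8-dien-12,6α-olid-15-oate (5αH 6βH 7αH; 10β-methyl 10α-vinyl)
Conditions: chiral Mo monoaryloxide pyrrolide alkylidene (5 mol%), made in situ from Mo(N-2,6-iPr2C6H3)(CHCMe2Ph)(2,5-Me2-pyrrolide)2 and the matched antipode of mono-TBS 3,3′-dibromo-octahydrobinaphthol; C6H6, 22 °C
Reagents that add atoms: none
Why: The Mo alkylidene should load onto a C10 vinyl group (the two vinyl-bound alkylidenes can interconvert through the methylidene and ethene), add across the enol ether C8=CH2 to a molybdacyclobutane and cyclorevert to the C8=C9 silyl enol ether and Mo=CH2, which leaves as ethene. The closest known reaction types are ring-closing metathesis of silyl enol ethers to cyclic silyl enol ethers and Mo-catalysed ring-closing metathesis that desymmetrises a divinyl quaternary carbon; their combination on one substrate is untested. The cyclohexene C5–C6–C7–C8=C9–C10 is closed by olefin metathesis between the enol-ether carbon C8 and a vinyl CH, the only closure available because any other alkene pairing would give a three- or four-membered ring. C10 becomes stereogenic here and is set by the choice of vinyl group: the catalyst must cyclise through the half-chair in which the remaining vinyl is pseudo-equatorial (α) and the methyl pseudo-axial (β). The substrate fixes that half-chair (trans-lactone at C6/C7, equatorial C5 side chain) but tells methyl from vinyl only weakly, so the step needs group selectivity from the chiral alkylidene, and the ligand antipode that reinforces the substrate is the one to use. Chemoselectivity should not be an issue, since vinyl groups on a quaternary carbon dimerise poorly and the ester and lactone are inert to Mo alkylidenes.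

Step 11
Reactants: 21 tert-butyl 8-(tert-butyldimethylsilyloxy)-3,13-dinorelema-1,8-dien-12,6α-olid-15-oate
Product: 22 tert-butyl 8-oxo-3,13-dinorelem-1-en-12,6α-olid-15-oate
Conditions: TBAF, AcOH, THF, 0 °C
Reagents that add atoms: none
Why: Fluoride-induced cleavage of the silyl enol ether with protonation at C9 (enol ether hydrolysis), buffered with acetic acid so that the β-acyloxy ketone is not exposed to base and C7 should keep its configuration.

Step 12
Reactants: 22 tert-butyl 8-oxo-3,13-dinorelem-1-en-12,6α-olid-15-oate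
Product: 23 tert-butyl 8β-hydroxy-3,13-dinorelem-1-en-12,6α-olid-15-oate
Conditions: L-Selectride, THF, −78 °C; AcOH quench at −78 °C
Reagents that add atoms: none
Why: Ketone reduction with a bulky hydride: the β-face axial approach to C8 is blocked by the axial C10 methyl, so hydride should arrive equatorially from the α face and give the axial 8β-alcohol, and the cold acidic quench should keep the alkoxide from attacking the lactone carbonyl.

Step 13
Reactants: 23 tert-butyl 8β-hydroxy-3,13-dinorelem-1-en-12,6α-olid-15-oate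
Product: 24 tert-butyl 8β-(triethylsilyloxy)-3,13-dinorelem-1-en-12,6α-olid-15-oate
Conditions: TESOTf, 2,6-lutidine, CH2Cl2, −78 °C
Reagents that add atoms: triethylsilyl trifluoromethanesulfonate, CC[Si](CC)(CC)OS(=O)(=O)C(F)(F)F
Why: Silyl ether protection of the hindered axial alcohol, so that no alkoxide sits next to the lactone during the enolate chemistry of step 14.

Step 14
Reactants: 24 tert-butyl 8β-(triethylsilyloxy)-3,13-dinorelem-1-en-12,6α-olid-15-oate
Product: 28 tert-butyl 8β-(triethylsilyloxy)elema-1,3,11(13)-trien-12,6α-olid-15-oate, via dilithium bis-enolate 25 (not isolated), via bis-Mannich base 26 (not isolated), via bis-ammonium iodide 27 (not isolated)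
Conditions: LDA (3 equiv), THF, −78 °C; Me2N=CH2+ I−, −78 °C → rt; then MeI, THF, rt; then DBU, rt
Reagents that add atoms: N,N-dimethylmethyleneiminium iodide (Eschenmoser's salt), C=[N+](C)C.[I-]
Why: Twofold Mannich reaction of the lactone and ester enolates with Eschenmoser's salt, then N-methylation and β-elimination of trimethylamine, should install both exocyclic methylenes (C13 on C11, C3 on C4); the transient sp3 centres at C11 and C4 are erased.

Step 15
Reactants: 28 tert-butyl 8β-(triethylsilyloxy)elema-1,3,11(13)-trien-12,6α-olid-15-oate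
Product: 29 tert-butyl 8β-hydroxyelema-1,3,11(13)-trien-12,6α-olid-15-oate
Conditions: HF·pyridine, pyridine, THF, 0 °C
Reagents that add atoms: none
Why: Fluoride desilylation of the TES ether in a weakly acidic medium, under which the 8β-hydroxyl should not translactonise and the tert-butyl ester should survive.

Step 16
Reactants: 29 tert-butyl 8β-hydroxyelema-1,3,11(13)-trien-12,6α-olid-15-oate; 30 tiglic acid [(E)-2-methylbut-2-enoic acid]
Product: 32 tert-butyl 8β-(tigloyloxy)elema-1,3,11(13)-trien-12,6α-olid-15-oate, via tigloyl trichlorobenzoyl anhydride 31 (not isolated)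
Conditions: 30, 2,4,6-Cl3C6H2COCl, Et3N, toluene, rt; then 29, DMAP, 40 °C
Reagents that add atoms: none
Why: Yamaguchi esterification: the mixed anhydride and DMAP should acylate the hindered axial 8β-alcohol with retention at C8, and the (E)-tiglate is the stable geometry.

Step 17
Reactants: 32 tert-butyl 8β-(tigloyloxy)elema-1,3,11(13)-trien-12,6α-olid-15-oate
Product: 33 8β-(tigloyloxy)elema-1,3,11(13)-trien-12,6α-olid-15-oic acid (CNP0256928.1; 5R,6R,7R,8R,10S)
Conditions: TFA/CH2Cl2 (1:4), 0 °C → rt
Reagents that add atoms: none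
Why: Acidolysis of the tert-butyl ester (loss of isobutene) should free the C15 acid without touching the lactone, the tiglate or the alkenes.

**Compound list**
1 | (E)-3-methylpenta-2,4-dien-1-ol | C=C/C(C)=C/CO | starting material
2 | triethyl orthoacetate | CCOC(C)(OCC)OCC | starting material
3 | (E)-1-ethoxy-1-[(3-methylpenta-2,4-dien-1-yl)oxy]ethene (mixed ketene acetal) | C=C/C(C)=C/COC(=C)OCC | intermediate (not isolated)
4 | ethyl 3-ethenyl-3-methylpent-4-enoate | CCOC(=O)CC(C)(C=C)C=C | intermediate
5 | 3-ethenyl-3-methylpent-4-enoic acid | OC(=O)CC(C)(C=C)C=C | intermediate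
6 | (S)-4-benzyl-1,3-oxazolidin-2-one | O=C1N[C@@H](Cc2ccccc2)CO1 | starting material
7 | 3-ethenyl-3-methylpent-4-enoic 2,2-dimethylpropanoic anhydride | CC(C)(C)C(=O)OC(=O)CC(C)(C=C)C=C | intermediate (not isolated)
8 | (S)-4-benzyl-3-(3-ethenyl-3-methylpent-4-enoyl)-1,3-oxazolidin-2-one | O=C1OC[C@H](Cc2ccccc2)N1C(=O)CC(C)(C=C)C=C | intermediate
9 | tert-butyl bromoacetate | BrCC(=O)OC(C)(C)C | starting material
10 | sodium (Z)-enolate of 8 | [Na+].O=C1OC[C@H](Cc2ccccc2)N1/C([O-])=C/C(C)(C=C)C=C | intermediate (not isolated)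
11 | tert-butyl (3S)-3-{[(4S)-4-benzyl-2-oxo-1,3-oxazolidin-3-yl]carbonyl}-4-ethenyl-4-methylhex-5-enoate | O=C1OC[C@H](Cc2ccccc2)N1C(=O)[C@@H](CC(=O)OC(C)(C)C)C(C)(C=C)C=C | intermediate
12 | tert-butyl (3S)-4-ethenyl-3-(hydroxymethyl)-4-methylhex-5-enoate | OC[C@@H](CC(=O)OC(C)(C)C)C(C)(C=C)C=C | intermediate
13 | tert-butyl (3S)-4-ethenyl-3-formyl-4-methylhex-5-enoate | O=C[C@@H](CC(=O)OC(C)(C)C)C(C)(C=C)C=C | intermediate
14 | methyl levulinate (methyl 4-oxopentanoate) | CC(=O)CCC(=O)OC | starting material
15 | methyl (Z)-4-(trimethylsilyloxy)pent-3-enoate | C/C(O[Si](C)(C)C)=C/CC(=O)OC | intermediate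
16 | 7-tert-butyl 1-methyl (3RS,4R,5S)-3-acetyl-4-hydroxy-5-(3-methylpenta-1,4-dien-3-yl)heptanedioate (Felkin adduct, both C7 epimers) | CC(=O)C(CC(=O)OC)[C@H](O)[C@@H](CC(=O)OC(C)(C)C)C(C)(C=C)C=C | intermediate (not isolated)
17 | tert-butyl (3S)-3-[(2R,3RS)-3-acetyl-5-oxooxolan-2-yl]-4-ethenyl-4-methylhex-5-enoate (cis/trans mixture at C7) | CC(=O)C1CC(=O)O[C@@H]1[C@@H](CC(=O)OC(C)(C)C)C(C)(C=C)C=C | intermediate (not isolated)
18 | tert-butyl (3S)-3-[(2R,3S)-3-acetyl-5-oxooxolan-2-yl]-4-ethenyl-4-methylhex-5-enoate (trans-lactone) | CC(=O)[C@H]1CC(=O)O[C@@H]1[C@@H](CC(=O)OC(C)(C)C)C(C)(C=C)C=C | intermediate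
19 | lithium enolate of 18 (C8–OLi, terminal CH2=) | [Li+].C=C([O-])[C@H]1CC(=O)O[C@@H]1[C@@H](CC(=O)OC(C)(C)C)C(C)(C=C)C=C | intermediate (not isolated)
20 | tert-butyl (3S)-3-[(2R,3S)-3-{1-[tert-butyl(dimethyl)silyloxy]ethenyl}-5-oxooxolan-2-yl]-4-ethenyl-4-methylhex-5-enoate (key-step precursor) | C=C(O[Si](C)(C)C(C)(C)C)[C@H]1CC(=O)O[C@@H]1[C@@H](CC(=O)OC(C)(C)C)C(C)(C=C)C=C | intermediate
21 | tert-butyl 8-(tert-butyldimethylsilyloxy)-3,13-dinorelema-1,8-dien-12,6α-olid-15-oate (trans-fused lactone; C5 side chain β; 10β-methyl, 10α-vinyl; key-step product) | C=C[C@]1(C)C=C(O[Si](C)(C)C(C)(C)C)[C@H]2CC(=O)O[C@@H]2[C@H]1CC(=O)OC(C)(C)C | intermediate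
22 | tert-butyl 8-oxo-3,13-dinorelem-1-en-12,6α-olid-15-oate | C=C[C@]1(C)CC(=O)[C@H]2CC(=O)O[C@@H]2[C@H]1CC(=O)OC(C)(C)C | intermediate
23 | tert-butyl 8β-hydroxy-3,13-dinorelem-1-en-12,6α-olid-15-oate (axial OH) | C=C[C@]1(C)C[C@@H](O)[C@H]2CC(=O)O[C@@H]2[C@H]1CC(=O)OC(C)(C)C | intermediate
24 | tert-butyl 8β-(triethylsilyloxy)-3,13-dinorelem-1-en-12,6α-olid-15-oate | C=C[C@]1(C)C[C@@H](O[Si](CC)(CC)CC)[C@H]2CC(=O)O[C@@H]2[C@H]1CC(=O)OC(C)(C)C | intermediate
25 | dilithium bis-enolate of 24 (lactone C11=C12 and ester C4=C15 enolates) | [Li+].[Li+].C=C[C@]1(C)C[C@@H](O[Si](CC)(CC)CC)[C@H]2C=C([O-])O[C@@H]2[C@H]1C=C([O-])OC(C)(C)C | intermediate (not isolated)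
26 | 11,4-bis(dimethylaminomethyl) derivative of 24 (epimers at C11 and C4) | C=C[C@]1(C)C[C@@H](O[Si](CC)(CC)CC)[C@H]2C(CN(C)C)C(=O)O[C@@H]2[C@H]1C(CN(C)C)C(=O)OC(C)(C)C | intermediate (not isolated)
27 | bis(trimethylammoniomethyl) diiodide from 26 | C=C[C@]1(C)C[C@@H](O[Si](CC)(CC)CC)[C@H]2C(C[N+](C)(C)C)C(=O)O[C@@H]2[C@H]1C(C[N+](C)(C)C)C(=O)OC(C)(C)C.[I-].[I-] | intermediate (not isolated)
28 | tert-butyl 8β-(triethylsilyloxy)elema-1,3,11(13)-trien-12,6α-olid-15-oate | C=C[C@]1(C)C[C@@H](O[Si](CC)(CC)CC)[C@H]2C(=C)C(=O)O[C@@H]2[C@H]1C(=C)C(=O)OC(C)(C)C | intermediate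
29 | tert-butyl 8β-hydroxyelema-1,3,11(13)-trien-12,6α-olid-15-oate | C=C[C@]1(C)C[C@@H](O)[C@H]2C(=C)C(=O)O[C@@H]2[C@H]1C(=C)C(=O)OC(C)(C)C | intermediate
30 | tiglic acid, (E)-2-methylbut-2-enoic acid | C/C=C(\C)C(=O)O | starting material
31 | (E)-2-methylbut-2-enoic 2,4,6-trichlorobenzoic anhydride | C/C=C(\C)C(=O)OC(=O)c1c(Cl)cc(Cl)cc1Cl | intermediate (not isolated)
32 | tert-butyl 8β-(tigloyloxy)elema-1,3,11(13)-trien-12,6α-olid-15-oate | C=C[C@]1(C)C[C@@H](OC(=O)/C(C)=C/C)[C@H]2C(=C)C(=O)O[C@@H]2[C@H]1C(=C)C(=O)OC(C)(C)C | intermediate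
33 | 8β-(tigloyloxy)elema-1,3,11(13)-trien-12,6α-olid-15-oic acid (CNP0256928.1) | C=C[C@]1(C)C[C@@H](OC(=O)/C(C)=C/C)[C@H]2C(=C)C(=O)O[C@@H]2[C@H]1C(=C)C(=O)O | target

**Totals**
Total steps: 17. Longest linear sequence: 16 (steps 1–6 and 8–17; step 7 is a one-step side branch).

**Steps most likely to fail**

Step 10 (key step). What may go wrong: the two vinyl-bound alkylidenes cyclise at similar rates, or the substrate bias opposes both ligand antipodes, so the vinyl groups are not told apart; the enol ether may also tie up the catalyst as a heteroatom-stabilised alkylidene. Fallback, from 20 back to 22: give up catalyst control and sort by separation. Triene 20 is closed with an achiral Ru–NHC o-isopropoxybenzylidene catalyst (toluene, 70 °C), which should give 21 together with the C10-epimeric silyl enol ether F1. The mixture is hydrolysed as in step 11 to ketone 22 and the C10-epimeric ketone F2. These are diastereomers with different chair substitution (axial vinyl in F2) and should separate on silica; 22 rejoins the route at step 12. The cost is that no more than the statistical share of 20 can reach 22, since F2 cannot be recycled.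

Step 8. What may go wrong: the enol silane reacts through its terminal isomer, the open transition state gives insufficient facial selectivity at C6, or BF3 erodes the tert-butyl ester. Fallback, from 13 (with 6) back to 18: replace substrate control by reagent control. Oxazolidinone 6 is N-acylated (n-BuLi, methyl 4-chloro-4-oxobutanoate) to the succinyl imide F3. Its dibutylboron (Z)-enolate (Bu2BOTf, iPr2NEt, CH2Cl2, −78 → 0 °C) adds to 13 to give the syn-aldol adduct F4, with C6 and C7 set by the auxiliary. F4 lactonises (CSA cat.) to the trans-lactone imide F5. LiOH/H2O2 then gives the lactone acid F6, oxalyl chloride with DMF (cat.) the acid chloride F7, and Me2CuLi (Et2O, −78 °C) the methyl ketone 18. The aldehyde's own preference with a (Z)-enolate opposes this adduct, so the reaction may be slow, but the auxiliary normally dominates.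

Step 4. What may go wrong: C-alkylation at the enolate carbon next to the quaternary centre is slow, and the sodium enolate decomposes (ketene loss of the auxiliary) before it is alkylated. Fallback, from 5 back to 11: alkylate without the auxiliary and use it afterwards as a resolving handle. Acid 5 is doubly deprotonated (LDA, 2.2 equiv, THF/DMPU) and alkylated with 9 to the racemic succinate half-ester F8. F8 is converted with oxalyl chloride to the acid chloride F9 and coupled with 6 (n-BuLi, THF, −78 °C). The two diastereomeric imides, 11 and its C5 epimer F10, are separated by chromatography; 11 rejoins the route at step 5.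

**Further compounds**
F1 | step 10 | C10 epimer of 21 (10α-methyl, 10β-vinyl) | C=C[C@@]1(C)C=C(O[Si](C)(C)C(C)(C)C)[C@H]2CC(=O)O[C@@H]2[C@H]1CC(=O)OC(C)(C)C
F2 | step 10 | C10 epimer of 22 (10α-methyl, 10β-vinyl) | C=C[C@@]1(C)CC(=O)[C@H]2CC(=O)O[C@@H]2[C@H]1CC(=O)OC(C)(C)C
F3 | step 8 | methyl 4-[(4S)-4-benzyl-2-oxo-1,3-oxazolidin-3-yl]-4-oxobutanoate | COC(=O)CCC(=O)N1[C@@H](Cc2ccccc2)COC1=O
F4 | step 8 | syn-aldol adduct of F3 and 13 (open hydroxy ester imide) | COC(=O)C[C@@H]([C@H](O)[C@@H](CC(=O)OC(C)(C)C)C(C)(C=C)C=C)C(=O)N1[C@@H](Cc2ccccc2)COC1=O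
F5 | step 8 | trans-lactone imide (N-acyl oxazolidinone at C8) | O=C([C@H]1CC(=O)O[C@@H]1[C@@H](CC(=O)OC(C)(C)C)C(C)(C=C)C=C)N1[C@@H](Cc2ccccc2)COC1=O
F6 | step 8 | (2R,3S)-2-[(3S)-1-tert-butoxy-4-ethenyl-4-methyl-1-oxohex-5-en-3-yl]-5-oxooxolane-3-carboxylic acid | OC(=O)[C@H]1CC(=O)O[C@@H]1[C@@H](CC(=O)OC(C)(C)C)C(C)(C=C)C=C
F7 | step 8 | acid chloride of F6 | ClC(=O)[C@H]1CC(=O)O[C@@H]1[C@@H](CC(=O)OC(C)(C)C)C(C)(C=C)C=C
F8 | step 4 | racemic 2-(2-tert-butoxy-2-oxoethyl)-3-ethenyl-3-methylpent-4-enoic acid | OC(=O)C(CC(=O)OC(C)(C)C)C(C)(C=C)C=C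
F9 | step 4 | racemic tert-butyl 3-(chlorocarbonyl)-4-ethenyl-4-methylhex-5-enoate | ClC(=O)C(CC(=O)OC(C)(C)C)C(C)(C=C)C=C
F10 | step 4 | tert-butyl (3R)-3-{[(4S)-4-benzyl-2-oxo-1,3-oxazolidin-3-yl]carbonyl}-4-ethenyl-4-methylhex-5-enoate (C5 epimer of 11) | O=C1OC[C@H](Cc2ccccc2)N1C(=O)[C@H](CC(=O)OC(C)(C)C)C(C)(C=C)C=C
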